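**Retrosynthetic overview** (chroman numbering O1, C2, C3, C4, C4a, C5–C8, C8a; ring A = benzo ring, ring B = 2-aryl ring, ring C = pyran ring)
1. After removal of one silyl group from ring B, ring C is opened at the C4–C4a bond, giving the (R)-aryl alkyl ether 15 with a primary iodide at C4 and a free C7 hydroxyl.
2. Enabling feature: C4a is the only unsubstituted ring A carbon ortho to O1 (C8 is blocked by the prenyl group), and it is para to the C7 hydroxyl and ortho to the C5 methoxyl. The C7 phenoxide therefore makes C4a a carbon nucleophile that closes ring C without acid, which the prenyl/ortho-phenol pair would not tolerate.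
3. The O1–C2 bond of 15 comes from a Mitsunobu inversion between the (S)-chloro alcohol 13 and 5-methoxy-2-prenylresorcinol 6. The two hydroxyls of 6 are equivalent, so ring A needs neither a protecting group nor regiocontrol.
4. The C2 stereocentre comes from a CBS reduction of β-chloro ketone 12; the prenyl group of 6 comes from directed ortho-metalation between two MOM ethers.
5. Ring order: rings A and B are bought as arenes, O1–C2 is made first, and ring C is formed last, in step 9.

Key step: step 9

Remark: the single stereocentre (C2) is (R) as read from the SMILES; 5-methoxybenzene-1,3-diol, prenyl bromide, 3-bromo-5-methoxyphenol and 3-chloropropanoyl chloride are taken as commercial.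

**Route**

Step 1
Reactants: 1 5-methoxybenzene-1,3-diol
Product: 2 1-methoxy-3,5-bis(methoxymethoxy)benzene
Conditions: NaH (2.4 equiv), DMF, 0 °C; MOMCl (2.4 equiv), 0 °C → rt
Reagents that add atoms: chloromethyl methyl ether (MOMCl), COCCl
Why: Double O-alkylation of the bis-phenoxide with the hard electrophile MOMCl (Williamson-type ether synthesis) should give the bis-acetal, which protects both hydroxyls and supplies the directing groups for step 2; no stereocentre is formed.

Step 2
Reactants: 2 1-methoxy-3,5-bis(methoxymethoxy)benzene; 3 1-bromo-3-methylbut-2-ene (prenyl bromide)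
Product: 5 5-methoxy-1,3-bis(methoxymethoxy)-2-(3-methylbut-2-en-1-yl)benzene, via aryllithium 4 (not isolated)
Conditions: n-BuLi (1.1 equiv), THF, 0 °C → rt; then CuI (10 mol%), 3, −78 °C → rt
Reagents that add atoms: none
Why: Directed ortho-metalation should lithiate the carbon flanked by the two OCH2OCH3 groups, the stronger directing groups, in preference to the carbons next to OCH3, and CuI-catalysed allylic substitution at the primary carbon of prenyl bromide should give the linear prenyl arene; no stereocentre is formed.

Step 3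
Reactants: 5 5-methoxy-1,3-bis(methoxymethoxy)-2-(3-methylbut-2-en-1-yl)benzene
Product: 6 5-methoxy-2-(3-methylbut-2-en-1-yl)benzene-1,3-diol
Conditions: HCl (3 M aq., catalytic amount), MeOH, rt → 40 °C, stopped at full conversion
Reagents that add atoms: none
Why: Acid-catalysed acetal exchange with methanol should free both phenols under conditions mild enough that the prenyl double bond does not add to the neighbouring hydroxyl, giving a C2v-symmetric diol whose two hydroxyls are equivalent.

Step 4
Reactants: 7 3-bromo-5-methoxyphenol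
Product: 8 (3-bromo-5-methoxyphenoxy)triisopropylsilane
Conditions: NaH (1.1 equiv), THF, 0 °C; TIPSCl (1.1 equiv), rt
Reagents that add atoms: chlorotriisopropylsilane (TIPSCl), CC(C)[Si](Cl)(C(C)C)C(C)C
Why: Silylation of the sodium phenoxide should give a triisopropylsilyl ether that withstands the organolithium, borane, Mitsunobu and alkoxide conditions ahead and is removed by fluoride at the end.

Step 5
Reactants: 8 (3-bromo-5-methoxyphenoxy)triisopropylsilane; 9 3-chloropropanoyl chloride
Product: 12 3-chloro-1-[3-methoxy-5-(triisopropylsilyloxy)phenyl]propan-1-one, via aryllithium 10 (not isolated), via arylzinc chloride 11 (not isolated)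
Conditions: n-BuLi (1.05 equiv), THF, −78 °C; ZnCl2 (1.1 equiv), −78 → 0 °C; Pd(PPh3)4 (3 mol%), 9 (1.2 equiv), 0 °C → rt
Reagents that add atoms: none
Why: Bromine–lithium exchange, transmetalation to zinc and Pd(PPh3)4-catalysed acylation of the arylzinc chloride (Negishi acylation) should give the ketone without over-addition, the weakly basic organozinc leaving the β-chloride in place.

Step 6
Reactants: 12 3-chloro-1-[3-methoxy-5-(triisopropylsilyloxy)phenyl]propan-1-one
Product: 13 (1S)-3-chloro-1-[3-methoxy-5-(triisopropylsilyloxy)phenyl]propan-1-ol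
Conditions: (R)-2-methyl-CBS-oxazaborolidine [(3aR)-1-methyl-3,3-diphenyltetrahydro-1H,3H-pyrrolo[1,2-c][1,3,2]oxazaborole] (10 mol%), BH3·SMe2, THF, 0 °C; MeOH, then aqueous work-up
Reagents that add atoms: none
Why: In the Corey–Bakshi–Shibata reduction the ketone should bind the (R)-oxazaborolidine–borane complex with its aryl group away from the catalyst, so that hydride goes to the face giving the (S)-alcohol, as is established for 3-chloro-1-arylpropan-1-ones; this sets the only stereocentre, in the configuration opposite to the final one because step 7 inverts it.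

Step 7
Reactants: 6 5-methoxy-2-(3-methylbut-2-en-1-yl)benzene-1,3-diol; 13 (1S)-3-chloro-1-[3-methoxy-5-(triisopropylsilyloxy)phenyl]propan-1-ol
Product: 14 3-{(1R)-3-chloro-1-[3-methoxy-5-(triisopropylsilyloxy)phenyl]propoxy}-5-methoxy-2-(3-methylbut-2-en-1-yl)phenol
Conditions: 6 (2 equiv), PPh3 (1.3 equiv), DIAD (1.3 equiv), THF, 0 °C → rt; excess 6 recovered
Reagents that add atoms: none
Why: In the Mitsunobu etherification the phenoxide of 6 should displace the oxyphosphonium of 13 in an SN2 reaction with inversion, (S)-C–OH becoming (R)-C–OAr as is known for 3-chloro-1-arylpropan-1-ols with ortho-substituted phenols; either hydroxyl of 6 gives the same mono-ether, the excess of 6 suppresses double etherification, and the primary chloride is inert.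

Step 8
Reactants: 14 3-{(1R)-3-chloro-1-[3-methoxy-5-(triisopropylsilyloxy)phenyl]propoxy}-5-methoxy-2-(3-methylbut-2-en-1-yl)phenol
Product: 15 3-{(1R)-3-iodo-1-[3-methoxy-5-(triisopropylsilyloxy)phenyl]propoxy}-5-methoxy-2-(3-methylbut-2-en-1-yl)phenol
Conditions: NaI (5 equiv), butan-2-one, 80 °C, dark
Reagents that add atoms: sodium iodide, [Na+].[I-]
Why: Finkelstein halide exchange, driven by precipitation of NaCl, should turn the primary chloride into the iodide needed for ring closure under neutral conditions that leave the phenol, the prenyl group and the benzylic ether stereocentre untouched.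

Step 9
Reactants: 15 3-{(1R)-3-iodo-1-[3-methoxy-5-(triisopropylsilyloxy)phenyl]propoxy}-5-methoxy-2-(3-methylbut-2-en-1-yl)phenol
Product: 18 (2R)-5-methoxy-2-[3-methoxy-5-(triisopropylsilyloxy)phenyl]-8-(3-methylbut-2-en-1-yl)-3,4-dihydro-2H-chromen-7-ol, via potassium phenoxide 16 (not isolated), via cyclohexadienone 17 (not isolated)
Conditions: KOtBu (1.05 equiv), t-BuOH/THF 4:1, 0.01 M, 25 → 50 °C; aq. NH4Cl
Reagents that add atoms: none
Why: KOtBu should convert the C7 hydroxyl into phenoxide 16, whose charge is delocalised onto the para carbon, the future C4a; this carbon displaces iodide from the primary C4 in an intramolecular SN2 reaction, and tautomerisation of the cross-conjugated dienone 17 restores ring A. The closest known reaction type is the intramolecular C-alkylation of phenoxides by tethered primary halides or sulfonates to give benzo-fused six-membered rings (anionic aryl participation of the Ar2-6 kind). Ring C closes in the 6-exo-tet mode, the O1–C2–C3 tether holding C4 over C4a. No stereocentre is created: the bonds at C2 are untouched, and the sp3 centre at C4a in 17 is erased on re-aromatisation. The step needs carbon over oxygen alkylation and C4a over C8: the phenoxide oxygen could reach C4 only through an eight-membered ring, intermolecular O-alkylation is held back by high dilution in a hydrogen-bonding solvent, C8 carries the prenyl group so that attack there would build a quaternary non-aromatisable centre, and C6 is out of reach of the tether. The absence of any Brønsted or Lewis acid keeps the prenyl group from cyclising onto the C7 hydroxyl.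

Step 10
Reactants: 18 (2R)-5-methoxy-2-[3-methoxy-5-(triisopropylsilyloxy)phenyl]-8-(3-methylbut-2-en-1-yl)-3,4-dihydro-2H-chromen-7-ol
Product: 19 3-[(2R)-7-hydroxy-5-methoxy-8-(3-methylbut-2-en-1-yl)-3,4-dihydro-2H-chromen-2-yl]-5-methoxyphenol
Conditions: TBAF (1.2 equiv), AcOH (1.2 equiv), THF, 0 °C
Reagents that add atoms: none
Why: Fluoride should cleave the aryl Si–O bond while the acetic acid buffer keeps the liberated electron-rich phenol protonated; the C2 benzylic ether stereocentre and the prenyl group are not affected.

**Compound list**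
1 | 5-methoxybenzene-1,3-diol | COc1cc(O)cc(O)c1 | starting material
2 | 1-methoxy-3,5-bis(methoxymethoxy)benzene | COCOc1cc(OC)cc(OCOC)c1 | intermediate
3 | 1-bromo-3-methylbut-2-ene (prenyl bromide) | CC(C)=CCBr | starting material
4 | [4-methoxy-2,6-bis(methoxymethoxy)phenyl]lithium | [Li]c1c(OCOC)cc(OC)cc1OCOC | intermediate
5 | 5-methoxy-1,3-bis(methoxymethoxy)-2-(3-methylbut-2-en-1-yl)benzene | COCOc1cc(OC)cc(OCOC)c1CC=C(C)C | intermediate
6 | 5-methoxy-2-(3-methylbut-2-en-1-yl)benzene-1,3-diol | COc1cc(O)c(CC=C(C)C)c(O)c1 | intermediate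
7 | 3-bromo-5-methoxyphenol | COc1cc(O)cc(Br)c1 | starting material
8 | (3-bromo-5-methoxyphenoxy)triisopropylsilane | COc1cc(Br)cc(O[Si](C(C)C)(C(C)C)C(C)C)c1 | intermediate
9 | 3-chloropropanoyl chloride | O=C(Cl)CCCl | starting material
10 | [3-methoxy-5-(triisopropylsilyloxy)phenyl]lithium | COc1cc([Li])cc(O[Si](C(C)C)(C(C)C)C(C)C)c1 | intermediate
11 | chloro[3-methoxy-5-(triisopropylsilyloxy)phenyl]zinc | COc1cc([Zn]Cl)cc(O[Si](C(C)C)(C(C)C)C(C)C)c1 | intermediate
12 | 3-chloro-1-[3-methoxy-5-(triisopropylsilyloxy)phenyl]propan-1-one | COc1cc(O[Si](C(C)C)(C(C)C)C(C)C)cc(C(=O)CCCl)c1 | intermediate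
13 | (1S)-3-chloro-1-[3-methoxy-5-(triisopropylsilyloxy)phenyl]propan-1-ol | COc1cc(O[Si](C(C)C)(C(C)C)C(C)C)cc([C@@H](O)CCCl)c1 | intermediate
14 | 3-{(1R)-3-chloro-1-[3-methoxy-5-(triisopropylsilyloxy)phenyl]propoxy}-5-methoxy-2-(3-methylbut-2-en-1-yl)phenol | COc1cc(O[Si](C(C)C)(C(C)C)C(C)C)cc([C@@H](CCCl)Oc2cc(OC)cc(O)c2CC=C(C)C)c1 | intermediate
15 | 3-{(1R)-3-iodo-1-[3-methoxy-5-(triisopropylsilyloxy)phenyl]propoxy}-5-methoxy-2-(3-methylbut-2-en-1-yl)phenol | COc1cc(O[Si](C(C)C)(C(C)C)C(C)C)cc([C@@H](CCI)Oc2cc(OC)cc(O)c2CC=C(C)C)c1 | intermediate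
16 | potassium 3-{(1R)-3-iodo-1-[3-methoxy-5-(triisopropylsilyloxy)phenyl]propoxy}-5-methoxy-2-(3-methylbut-2-en-1-yl)phenolate | COc1cc(O[Si](C(C)C)(C(C)C)C(C)C)cc([C@@H](CCI)Oc2cc(OC)cc([O-])c2CC=C(C)C)c1.[K+] | intermediate
17 | (2R)-5-methoxy-2-[3-methoxy-5-(triisopropylsilyloxy)phenyl]-8-(3-methylbut-2-en-1-yl)-2,3,4,4a-tetrahydro-7H-chromen-7-one (C4a configuration undefined) | O=C1C=C(OC)C2CC[C@H](c3cc(OC)cc(O[Si](C(C)C)(C(C)C)C(C)C)c3)OC2=C1CC=C(C)C | intermediate
18 | (2R)-5-methoxy-2-[3-methoxy-5-(triisopropylsilyloxy)phenyl]-8-(3-methylbut-2-en-1-yl)-3,4-dihydro-2H-chromen-7-ol | COc1cc(O[Si](C(C)C)(C(C)C)C(C)C)cc([C@H]2CCc3c(OC)cc(O)c(CC=C(C)C)c3O2)c1 | intermediate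
19 | 3-[(2R)-7-hydroxy-5-methoxy-8-(3-methylbut-2-en-1-yl)-3,4-dihydro-2H-chromen-2-yl]-5-methoxyphenol | COc1cc(O)cc([C@H]2CCc3c(OC)cc(O)c(CC=C(C)C)c3O2)c1 | target

**Step count**
Total steps: 10. Longest linear sequence: 7 steps (steps 4, 5, 6, 7, 8, 9, 10 from compound 7; equally steps 1, 2, 3, 7, 8, 9, 10 from compound 1).

**Steps most likely to fail**

Step 9 (key ring closure). What may go wrong: the phenoxide may be alkylated at oxygen by a second molecule, leading to oligomers, or the prenyl-bearing carbon C8 may attack in place of C4a and give a dearomatised dienone that cannot re-aromatise. Fallback: setting out from 15, the C7 hydroxyl would be silylated (TIPSOTf, 2,6-lutidine, CH2Cl2, 0 °C) to the bis-silyl iodide F1. Ring C would then be closed at the same bond by the Pd(PPh3)4-catalysed ring-forming aromatic C–H alkylation known for unactivated alkyl iodides (K3PO4, 1,4-dioxane, 100 °C). In this reaction zerovalent palladium activates the C–I bond by single-electron transfer, the primary C4 radical adds to C4a, and the cyclohexadienyl radical is re-aromatised, giving the bis-silyl chroman F2. With no phenoxide present O-alkylation is excluded, and radical addition at the substituted C8 is reversible. TBAF/AcOH in THF would remove both silyl groups, and the sequence comes back to the route at 19.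

Step 7 (Mitsunobu etherification). What may go wrong: double etherification of the diol, slow coupling of the ortho-substituted phenol with competing elimination of the activated alcohol, or partial loss of configuration through ionisation of the benzylic oxyphosphonium. Fallback: setting out from 8 and 6, the stereocentre would be set by the catalyst instead of by reduction and inversion.
- Heck reaction of 8 with methyl acrylate (Pd(OAc)2, P(o-tol)3, Et3N, DMF, 100 °C) would give the cinnamate F3.
- i-Bu2AlH (CH2Cl2, −78 °C) would give the cinnamyl alcohol F4, and methyl chloroformate/pyridine the methyl carbonate F5.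
- Enantioselective allylic etherification of F5 with excess 6 under [Ir(cod)Cl]2 and a binaphthol-derived phosphoramidite ligand (K3PO4, THF) is a reaction type that gives branched aryl allyl ethers from cinnamyl carbonates and phenoxides under catalyst control. With the ligand enantiomer chosen accordingly it would give the (R)-branched ether F6.
- Hydroboration of the vinyl group with 9-borabicyclo[3.3.1]nonane, which leaves the trisubstituted prenyl alkene alone, followed by NaBO3 oxidation, would give the primary alcohol F7.
- I2/PPh3/imidazole would convert F7 into the iodide, so the sequence comes back to the route at 15.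

Step 5 (acylation to the β-chloro ketone). What may go wrong: loss of HCl from the β-chloro ketone to the aryl vinyl ketone under the organometallic conditions, followed by further addition to that enone. Fallback: setting out from 8, bromine–lithium exchange (n-BuLi, THF, −78 °C) and addition to acrolein would give the allylic alcohol F8. MnO2 (CH2Cl2, rt) would oxidise it to the aryl vinyl ketone F9, and conjugate addition of HCl (HCl in 1,4-dioxane, 0 °C) would install the chloride last, coming back to the route at 12.

**Further compounds**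
F1 | step 9 | triisopropyl{3-[(1R)-3-iodo-1-[3-methoxy-5-(triisopropylsilyloxy)phenyl]propoxy]-5-methoxy-2-(3-methylbut-2-en-1-yl)phenoxy}silane | COc1cc(O[Si](C(C)C)(C(C)C)C(C)C)cc([C@@H](CCI)Oc2cc(OC)cc(O[Si](C(C)C)(C(C)C)C(C)C)c2CC=C(C)C)c1
F2 | step 9 | (2R)-5-methoxy-2-[3-methoxy-5-(triisopropylsilyloxy)phenyl]-8-(3-methylbut-2-en-1-yl)-7-(triisopropylsilyloxy)-3,4-dihydro-2H-chromene | COc1cc(O[Si](C(C)C)(C(C)C)C(C)C)cc([C@H]2CCc3c(OC)cc(O[Si](C(C)C)(C(C)C)C(C)C)c(CC=C(C)C)c3O2)c1
F3 | step 7 | methyl (E)-3-[3-methoxy-5-(triisopropylsilyloxy)phenyl]prop-2-enoate | COC(=O)/C=C/c1cc(OC)cc(O[Si](C(C)C)(C(C)C)C(C)C)c1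
F4 | step 7 | (E)-3-[3-methoxy-5-(triisopropylsilyloxy)phenyl]prop-2-en-1-ol | OC/C=C/c1cc(OC)cc(O[Si](C(C)C)(C(C)C)C(C)C)c1
F5 | step 7 | methyl (E)-3-[3-methoxy-5-(triisopropylsilyloxy)phenyl]prop-2-en-1-yl carbonate | COC(=O)OC/C=C/c1cc(OC)cc(O[Si](C(C)C)(C(C)C)C(C)C)c1
F6 | step 7 | 3-{(1R)-1-[3-methoxy-5-(triisopropylsilyloxy)phenyl]prop-2-en-1-yloxy}-5-methoxy-2-(3-methylbut-2-en-1-yl)phenol | COc1cc(O[Si](C(C)C)(C(C)C)C(C)C)cc([C@@H](C=C)Oc2cc(OC)cc(O)c2CC=C(C)C)c1
F7 | step 7 | (3R)-3-[3-hydroxy-5-methoxy-2-(3-methylbut-2-en-1-yl)phenoxy]-3-[3-methoxy-5-(triisopropylsilyloxy)phenyl]propan-1-ol | COc1cc(O[Si](C(C)C)(C(C)C)C(C)C)cc([C@@H](CCO)Oc2cc(OC)cc(O)c2CC=C(C)C)c1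
F8 | step 5 | 1-[3-methoxy-5-(triisopropylsilyloxy)phenyl]prop-2-en-1-ol (racemic) | COc1cc(O[Si](C(C)C)(C(C)C)C(C)C)cc(C(O)C=C)c1
F9 | step 5 | 1-[3-methoxy-5-(triisopropylsilyloxy)phenyl]prop-2-en-1-one | COc1cc(O[Si](C(C)C)(C(C)C)C(C)C)cc(C(=O)C=C)c1
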